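The ester carbinol carbon C1′ (the O–CH2 of the heneicosyl chain) is read as a formaldehyde carbon, and the C1′–C2′ bond as the union of an acyloxymethyl radical with the terminal carbon of 1-eicosene. One flask joins four components: 2,3-dimethoxybenzoyl chloride, paraformaldehyde, 1-eicosene and a hydrosilane. Acyl chloride and formaldehyde first give the precursor, a chloromethyl benzoate. Nickel hydride catalysis then couples it with the olefin in the anti-Markovnikov sense. The step exploits the ester oxygen on C1′, which activates the C–halogen bond and stabilises the radical, and the unbranched chain C2′–C21′, which maps onto a terminal alkene. The catechol oxygens at C2 and C3 of the benzene ring travel as methyl ethers, cleaved last.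

Key step: step 1

Assumption: paraformaldehyde is drawn as monomeric formaldehyde, the species it delivers. The target has no stereocentre, so none has to be set.

Step 1
Reactants: 1 2,3-dimethoxybenzoyl chloride; 2 paraformaldehyde; 3 1-eicosene
Product: 6 heneicosyl 2,3-dimethoxybenzoate, via chloromethyl ester 4 (not isolated), via iodomethyl ester 5 (not isolated)
Conditions: (a) 1 (1.5 equiv relative to 3), 2 (1.1 equiv CH2O per 1), ZnCl2 (2 mol %), neat melt, 60 °C, then brief evacuation; (b) same flask: 3, NiBr2·diglyme (10 mol %), dtbbpy (15 mol %), NaI (30 mol %), (EtO)2MeSiH, Na2CO3, DMA/THF, 30 °C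
Reagents that add atoms: none
Why: Formaldehyde inserts into the C(=O)–Cl bond of 1 under ZnCl2 catalysis (the classical acyl halide–aldehyde addition) to give chloromethyl ester 4, which iodide turns by Finkelstein exchange into the more easily activated iodomethyl ester 5. A bipyridine-ligated Ni–H formed from the silane inserts 3 to give the primary eicosyl–nickel species, Ni(I) abstracts the halogen of 4 or 5 to give the acyloxymethyl radical, and radical capture followed by reductive elimination from Ni(III) forms the OCH2–CH2 bond. The closest known reaction type is the NiH-catalysed reductive hydroalkylation of terminal olefins with alkyl halides, including its four-component form in which a 1-haloalkyl ester is made in the flask from an aldehyde and an acyl halide; 4 is the formaldehyde-derived parent of that electrophile class. No ring is closed and no stereocentre is formed. The step needs linear regioselectivity, which the monosubstituted olefin and the preference of the bipyridine–nickel hydride for the unhindered primary alkyl–nickel secure, and cross-coupling over homocoupling or hydrodehalogenation, which rests on the two partners entering the cycle by different elementary steps (migratory insertion against halogen abstraction) and on the weak, oxygen-activated C–halogen bond. The aryl methyl ethers and the benzoate carbonyl are inert to the silane and to Ni–H at 30 °C.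

Step 2
Reactants: 6 heneicosyl 2,3-dimethoxybenzoate
Product: 8 gentiside I (heneicosyl 2,3-dihydroxybenzoate), via cyclic bromoborate 7 (not isolated)
Conditions: BBr3 (3 equiv), CH2Cl2, −40 → 0 °C; then ice-water
Reagents that add atoms: none
Why: This is a BBr3-mediated aryl methyl ether cleavage in which boron binds the ether oxygens (the C2 oxygen assisted by chelation to the ester carbonyl), bromide removes each methyl group by SN2 attack far faster than it attacks the primary O–CH2 of the long-chain benzoate at or below 0 °C, and the cyclic bromoborate 7 is hydrolysed to the free catechol on work-up.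

Compound list
1 | 2,3-dimethoxybenzoyl chloride | COc1cccc(C(=O)Cl)c1OC | starting material
2 | paraformaldehyde (drawn as formaldehyde) | C=O | starting material
3 | 1-eicosene (unbranched C20 terminal alkene) | C=CCCCCCCCCCCCCCCCCCCC | starting material
4 | chloromethyl 2,3-dimethoxybenzoate | COc1cccc(C(=O)OCCl)c1OC | intermediate
5 | iodomethyl 2,3-dimethoxybenzoate | COc1cccc(C(=O)OCI)c1OC | intermediate
6 | heneicosyl 2,3-dimethoxybenzoate | CCCCCCCCCCCCCCCCCCCCCOC(=O)c1cccc(OC)c1OC | intermediate
7 | heneicosyl 2-bromo-1,3,2-benzodioxaborole-4-carboxylate (cyclic bromoborate of the catechol) | CCCCCCCCCCCCCCCCCCCCCOC(=O)c1cccc2OB(Br)Oc12 | intermediate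
8 | gentiside I, heneicosyl 2,3-dihydroxybenzoate | CCCCCCCCCCCCCCCCCCCCCOC(=O)c1cccc(O)c1O | target

Total step count: 2. Longest linear sequence: 2 steps. The route has only two steps, so both are ranked.

1. Step 1. Reduction or solvolysis of the halomethyl ester may outrun its capture by the alkyl–nickel species. Acyl chloride left over from an incomplete formaldehyde insertion may acylate the alkyl–nickel. Chain walking may erode the linear selectivity. The fallback replaces nickel catalysis with a peroxide-initiated radical chain that builds the same OCH2–CH2 bond. It sets out from 4 and 3 and comes back at 6.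
   - Compound 4 is taken from stage (a) and purified by short-path distillation.
   - It is treated with potassium O-ethyl xanthate in acetone at 0 °C to give S-[(2,3-dimethoxybenzoyl)oxymethyl] O-ethyl dithiocarbonate F1.
   - Lauroyl peroxide, added in portions in refluxing ethyl acetate, drives the degenerative xanthate-transfer addition of F1 to 3. This should give racemic 3-[(ethoxycarbonothioyl)sulfanyl]heneicosyl 2,3-dimethoxybenzoate F2.
   - Reductive removal of the xanthate group with (Me3Si)3SiH and AIBN in toluene at 80 °C gives 6.

2. Step 2. Bromide attack on the alkyl–oxygen bond of the ester may compete with ether cleavage, the less activated C3 methyl ether may be cleaved incompletely, and the liberated catechol may be oxidised during work-up. The fallback changes the masking strategy to a neutral hydrogenolytic release. It sets out from 2 and 3 and comes back at 8.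
   - Commercial 2,3-bis(benzyloxy)benzoic acid F3 is converted with oxalyl chloride and catalytic DMF in CH2Cl2 into 2,3-bis(benzyloxy)benzoyl chloride F4.
   - F4 is carried with 2 and 3 through the same one-flask sequence. It passes through chloromethyl 2,3-bis(benzyloxy)benzoate F5 and iodomethyl 2,3-bis(benzyloxy)benzoate F6 to heneicosyl 2,3-bis(benzyloxy)benzoate F7.
   - Hydrogenolysis (H2, Pd/C, EtOAc/THF, room temperature) removes both benzyl groups without touching the alkyl ester and gives 8.

Further compounds
F1 | step 1 | S-[(2,3-dimethoxybenzoyl)oxymethyl] O-ethyl dithiocarbonate | CCOC(=S)SCOC(=O)c1cccc(OC)c1OC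
F2 | step 1 | racemic 3-[(ethoxycarbonothioyl)sulfanyl]heneicosyl 2,3-dimethoxybenzoate | CCCCCCCCCCCCCCCCCCC(CCOC(=O)c1cccc(OC)c1OC)SC(=S)OCC
F3 | step 2 | 2,3-bis(benzyloxy)benzoic acid | OC(=O)c1cccc(OCc2ccccc2)c1OCc1ccccc1
F4 | step 2 | 2,3-bis(benzyloxy)benzoyl chloride | ClC(=O)c1cccc(OCc2ccccc2)c1OCc1ccccc1
F5 | step 2 | chloromethyl 2,3-bis(benzyloxy)benzoate | ClCOC(=O)c1cccc(OCc2ccccc2)c1OCc1ccccc1
F6 | step 2 | iodomethyl 2,3-bis(benzyloxy)benzoate | ICOC(=O)c1cccc(OCc2ccccc2)c1OCc1ccccc1
F7 | step 2 | heneicosyl 2,3-bis(benzyloxy)benzoate | CCCCCCCCCCCCCCCCCCCCCOC(=O)c1cccc(OCc2ccccc2)c1OCc1ccccc1
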